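The pyran ring (O1, C2, C3, C4, C4a, C8a) is disconnected across both C4–C4a and O1–C2, which leads back to an open tetrahydroxychalcone and an acyclic C10 hydroxy-enal. One chiral-acid-catalysed operation joins the enal carbonyl carbon to C4a, the only benzene carbon flanked by two oxygen-bearing carbons (C5, C8a), ionises the adduct to an oxatriene/allyl cation paired with the chiral anion, and closes O1 onto C2 by oxa-6π cyclisation, setting the sole stereocentre. The C5 hydroxyl stays chelated to the C6 ketone, so only O1 can close, and the C8 hydroxyl beside O1 anchors the catalyst. Enal E/Z isomers and the racemic adduct converge.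

Key step: step 3

Remark on numbering: chromene numbering of the target is used; in chalcone 5 the corresponding atoms are C3′ (= C4a), O4′ (= O1), 2′-OH (= 5-OH) and 5′-OH (= 8-OH).

Remark on the chemistry (assumption): the sense of asymmetric induction in step 3 cannot be predicted with confidence. The (R)-configured acid is written; its (S)-antipode would be used without other change if that is the one that leads to the (S)-chromene.

Step 1
Reactants: 1 7-hydroxy-3,7-dimethyloctanal (hydroxycitronellal, racemic)
Product: 2 (E)-7-hydroxy-3,7-dimethyloct-2-enal (may contain the 2Z isomer)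
Conditions: IBX (1.5 equiv), DMSO, 70 °C
Reagents that add atoms: none
Why: IBX-mediated α,β-dehydrogenation of an aldehyde (through its enol) should introduce the C2=C3 double bond, the tertiary alcohol cannot be oxidised, and the E/Z ratio is of no consequence because both isomers converge in step 3.

Step 2
Reactants: 3 1-(2,4,5-trihydroxyphenyl)ethanone; 4 4-hydroxybenzaldehyde
Product: 5 (E)-3-(4-hydroxyphenyl)-1-(2,4,5-trihydroxyphenyl)prop-2-en-1-one
Conditions: dry HCl (ca. 3 M in EtOH), rt, Ar
Reagents that add atoms: none
Why: Acid-catalysed Claisen–Schmidt (aldol) condensation followed by dehydration should give the thermodynamically favoured (E)-enone without phenol protection, acid being chosen because the hydroxyquinol ring is oxidised in alkali.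

Step 3
Reactants: 5 (E)-3-(4-hydroxyphenyl)-1-(2,4,5-trihydroxyphenyl)prop-2-en-1-one; 2 (E)-7-hydroxy-3,7-dimethyloct-2-enal
Product: 8 (S,E)-1-[5,8-dihydroxy-2-(4-hydroxy-4-methylpentyl)-2-methyl-2H-chromen-6-yl]-3-(4-hydroxyphenyl)prop-2-en-1-one, via hydroxyalkyl adduct 6 (not isolated), via oxatriene 7 (not isolated)
Conditions: 2 (1.5 equiv), (R)-3,3′-bis(2,4,6-triisopropylphenyl)-BINOL N-triflylphosphoramide (10 mol %), EtOAc–PhMe 1:1, 0 → 25 °C, Ar, dark
Reagents that add atoms: none
Why: Proposed new method: the strong chiral acid is expected to catalyse ortho-hydroxyalkylation of C3′ of 5 by the protonated enal (C4–C4a bond, adduct 6), to ionise 6 with loss of water to the delocalised allyl cation, which is the O-protonated form of oxatriene 7 held as a contact ion pair with the chiral phosphoramide anion, and to let O4′ close onto the cation terminus. The closest known reaction types are the racemic amine-salt or Brønsted acid chromenylation of resorcinols with enals (Knoevenagel/oxa-6π cascade) and the chiral Brønsted acid-catalysed asymmetric allylic substitution of aryl-substituted 2-(3-hydroxyalkenyl)phenols to 2,2-disubstituted 2H-chromenes; neither has been shown for a methyl/alkyl terminus or in one flask from a phenol and an enal. The pyran ring closes by oxa-6π electrocyclisation of the s-cis oxatriene, which is equivalent to 6-endo capture of the allyl terminus C2 by O1. C2 is the only new stereocentre and is set in this closure under catalyst control: the anion, hydrogen-bonded to O1 and to the neighbouring C8 hydroxyl, should favour one helical sense of the oxatriene and hence one face of C2, the (R)-acid being assumed to give (S) as stated in the remark. The step is stereoconvergent, since the E and Z isomers of 2 and both enantiomers of 6 merge in one cation with a low C2–C3 rotation barrier. It needs attack at C3′ and closure on O4′ and not O2′, which the substrate secures because C3′ is the only ring CH between two hydroxyls and the 2′-hydroxyl stays hydrogen-bonded to the ketone, and it needs an irreversible closure, for which low temperature, darkness and the low basicity of the aryl ether oxygen of 8 are relied on.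

Compound list
1 | 7-hydroxy-3,7-dimethyloctanal (hydroxycitronellal, racemic) | CC(CCCC(C)(C)O)CC=O | starting material
2 | (E)-7-hydroxy-3,7-dimethyloct-2-enal (2Z isomer may be present) | CC(C)(O)CCC/C(C)=C/C=O | intermediate
3 | 1-(2,4,5-trihydroxyphenyl)ethanone | CC(=O)c1cc(O)c(O)cc1O | starting material
4 | 4-hydroxybenzaldehyde | O=Cc1ccc(O)cc1 | starting material
5 | (E)-3-(4-hydroxyphenyl)-1-(2,4,5-trihydroxyphenyl)prop-2-en-1-one | O=C(/C=C/c1ccc(O)cc1)c1cc(O)c(O)cc1O | intermediate
6 | (E)-1-[3-(1,7-dihydroxy-3,7-dimethyloct-2-en-1-yl)-2,4,5-trihydroxyphenyl]-3-(4-hydroxyphenyl)prop-2-en-1-one (racemic carbinol, side-chain alkene E/Z) | CC(C)(O)CCCC(C)=CC(O)c1c(O)c(C(=O)/C=C/c2ccc(O)cc2)cc(O)c1O | intermediate (not isolated)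
7 | 2,5-dihydroxy-4-[(E)-3-(4-hydroxyphenyl)prop-2-enoyl]-6-(7-hydroxy-3,7-dimethyloct-2-enylidene)cyclohexa-2,4-dien-1-one (oxatriene, vinylogous o-quinone methide) | CC(C)(O)CCCC(C)=CC=C1C(=O)C(O)=CC(C(=O)/C=C/c2ccc(O)cc2)=C1O | intermediate (not isolated)
8 | (S,E)-1-[5,8-dihydroxy-2-(4-hydroxy-4-methylpentyl)-2-methyl-2H-chromen-6-yl]-3-(4-hydroxyphenyl)prop-2-en-1-one | CC(C)(O)CCC[C@@]1(C)C=Cc2c(O)c(C(=O)/C=C/c3ccc(O)cc3)cc(O)c2O1 | target

Total step count: 3. Longest linear sequence: 2 steps (3 → 5 → 8, or 1 → 2 → 8).

Steps most likely to fail

Step 3 (Proposed new method). Four processes may go wrong: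
- C–C bond formation at the acyl-deactivated ring may be too slow at the temperature needed for ion-pair control.
- The catalyst may discriminate poorly between methyl and methylene at C2, giving low enantioselectivity.
- The acid may isomerise the 2′-hydroxychalcone to the flavanone or let the side-chain tertiary hydroxyl capture the cation.
- The product may re-ionise and partly racemise.

The fallback uses known chemistry and replaces asymmetric catalysis by resolution. It sets out from 5 and 2: ethylenediammonium diacetate (20 mol %) in toluene–DMF at 100 °C effects the established racemic Knoevenagel/oxa-6π chromenylation and should give the racemic chromene chalcone F1. Its enantiomers are then separated by preparative chiral SFC on a polysaccharide carbamate phase, and the (S)-enantiomer is 8, where the fallback rejoins the route.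

Step 2. The unprotected acid condensation may be diverted by intramolecular oxa-Michael closure to the flavanone and by oligomerisation of the electron-rich partners. The fallback sets out from 3 and 4 and uses protection and base:
- 3 with MOMCl/i-Pr2NEt (2.2 equiv, CH2Cl2, 0 °C) should give 1-[2-hydroxy-4,5-bis(methoxymethoxy)phenyl]ethanone F2, the chelated 2-hydroxyl staying free.
- 4 is converted in the same way into 4-(methoxymethoxy)benzaldehyde F3.
- KOH-mediated Claisen–Schmidt condensation of F2 with F3 (EtOH/H2O, rt, Ar) should give the tris-MOM chalcone F4.
- 3 M HCl in MeOH at 40 °C removes the three MOM groups and comes back to the route at 5.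

Step 1. Over-dehydrogenation to the dienal and incomplete conversion of the β-branched aldehyde may occur. The fallback sets out from 1 and replaces direct dehydrogenation by selenoxide elimination. Amine-catalysed α-selenenylation (N-(phenylseleno)phthalimide, 10 mol % L-prolinamide, CH2Cl2, rt) should give 7-hydroxy-3,7-dimethyl-2-(phenylselanyl)octanal F5. Oxidation with NaIO4 (THF/H2O, 0 °C) and syn-elimination of the selenoxide, for which only the C3–H is available, comes back to the route at 2.

Further compounds
F1 | step 3 | racemic (E)-1-[5,8-dihydroxy-2-(4-hydroxy-4-methylpentyl)-2-methyl-2H-chromen-6-yl]-3-(4-hydroxyphenyl)prop-2-en-1-one | CC(C)(O)CCCC1(C)C=Cc2c(O)c(C(=O)/C=C/c3ccc(O)cc3)cc(O)c2O1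
F2 | step 2 | 1-[2-hydroxy-4,5-bis(methoxymethoxy)phenyl]ethanone | CC(=O)c1cc(OCOC)c(OCOC)cc1O
F3 | step 2 | 4-(methoxymethoxy)benzaldehyde | COCOc1ccc(C=O)cc1
F4 | step 2 | (E)-1-[2-hydroxy-4,5-bis(methoxymethoxy)phenyl]-3-[4-(methoxymethoxy)phenyl]prop-2-en-1-one | COCOc1ccc(/C=C/C(=O)c2cc(OCOC)c(OCOC)cc2O)cc1
F5 | step 1 | 7-hydroxy-3,7-dimethyl-2-(phenylselanyl)octanal | CC(CCCC(C)(C)O)C([Se]c1ccccc1)C=O
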